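At early times Z entering from the gas meets G in excess and reacts with a half-life of 0.57 min, shorter than the transfer time of 6.24 min, so gas supply sets the pace at first.

    J ⇌ G.Z, rate k1*(cs1 - [G.Z]) while solid is left; crystals form when [G.Z] > cs1 (cs1 = 19 mM, k1 = 0.0437 /s)
    Z + G.Z → Z.G.Z (k2 = 0.00295 /M/s)
    G.Z ⇌ X (K3 = 2.7, k3 = 1.99 × 10⁻⁴ /s)
    D ⇌ Z, rate k4*(csat - [Z]) (k4 = 0.00267 /s, csat = 11 mM)
    G + Z → G.Z (k5 = 0.107 /M/s)

G 0.19 M; D 11 mM (held); time 3.0 h

- what is said of G.Z includes J
- J is a solid; its amount is given per volume of the solution
- at the start none of Z is dissolved
- run time (flask): 3.0 h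

- G.Z and J together at 3.0 h, in percent of the G charged
- concentration of Z in solution at 1.5 h, in percent of saturation
- the change that raises the amount of G.Z and J together at 3.0 h, in percent of the G charged most ("none" if none brings more than 2 percentage points) (dusk / autumn / noon / dawn / none)
- amount of G.Z and J together at 3.0 h, in percent of the G charged, after dusk

- dusk: doubling the transfer coefficient of step 4, all else as stated
- autumn: doubling the saturation concentration of D, all else as stated
- noon: doubling the solubility in step 1, all else as stated
- dawn: doubling the dissolution coefficient of step 1, all else as stated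

**The crossing.** The crossing concentration Gc, the transfer coefficient over the rate constant of G + Z, is 25.0 mM. With Z in quasi-steady balance, it stands at Gc/(Gc + [G]) of saturation, and G falls at F[G]/(Gc + [G]). Here F, the transfer coefficient times saturation, is 106 mM/h. Well above Gc, transfer is the rate-limiting step; well below it, G decays pseudo-first-order. Integrated from the charge c: c − [G] + Gc ln(c/[G]) = Ft.

**What counts.** The dissolution coefficient hardly counts: crystals taking up F need an excess of 0.672 mM over the solubility S of 19 mM, so dissolved G.Z stays near S once crystals have formed. An error in S passes in proportion into the loss to X, which rises toward K·S, K being the equilibrium constant, or 27.0 % of the charge. The over-reaction constant scales a small term, (its constant)·S·ln(c/[G]) over the rate constant of G + Z. Gas settings act at the end on the G still unconverted, reckoned below, and on the Z.G.Z term.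

**The numbers.** At 1.5 h, the balance gives [G] near 60.7 mM, so Z stands at 29.2 % of saturation. At 3.0 h, [G] ≈ c·exp((c − Ft)/Gc) = 1.16 mM, or 0.611 % of the charge, which is less than the 2 percentage points threshold. X takes 14.8 % and Z.G.Z 1.41 %, leaving y at 83.2 %. After dusk, the same terms give 82.7 %. Noon doubles the X term and autumn enlarges the Z.G.Z term, so this reckoning chooses none.

**The forecast.** The forecast gave 81.5 %, 28 %, 82.5 % and none, its y below this reckoning, holding that "Gas transfer limits the run".

**The result.** The flask gives 83.1 %, 27.6 %, 82.8 % and none. In this flask G stands at 33.0 % of the charge at 1.50 h and 0.930 % at 3.00 h, while Gc is 13.1 % of it. At 3.0 h in this flask, dissolved G.Z goes forward to X 6.9 times as fast as to Z.G.Z. In the neighbour flask charged with 0.76 M of G, supply by 3.0 h leaves about 442 mM, above Gc, and the balance puts G at 59.9 % of its charge. That flask holds 60 % of its charge as G, with y at 36.2 %.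

The constants were chosen freely; what happens was integrated by code.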